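**Retrosynthetic overview**
1. Tauranin ⇒ 2-(drim-8(12)-en-11-yl)-5-(hydroxymethyl)benzene-1,3-diol. The last bond made is the ring C–O bond that turns this resorcinol into the hydroxy-para-quinone; its two free ring CH positions are symmetry-equivalent, so only one hydroxyquinone can form.
2. Resorcinol ⇒ (hydride unmasking) bis-pivalate benzoate ⇒ (C11–aryl bond, Negishi) albicanyl zinc iodide + methyl 4-bromo-3,5-bis(pivaloyloxy)benzoate.
3. Albicanyl iodide ⇒ (anti elimination to the exocyclic alkene) 11-iododriman-8α-ol ⇒ (alkoxy-radical C–C scission, loss of the lactone carbonyl carbon) sclareolide lactol ⇒ (+)-sclareolide.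
4. Ring order: decalin rings A and B with C5, C9 and C10 come ready-made from (+)-sclareolide; the benzene ring is bought; the quinone ring is generated from it only in the final C–O bond-forming step.

Assumption: (+)-sclareolide and methyl 4-bromo-3,5-dihydroxybenzoate are bought as catalogue chemicals.
Numbering note: drimane numbering is used for the decalin (C11 = CH2 on C9; C12 = the carbon on C8); all decalin compounds have 5α-H, 9α-H and 10β-CH3.

**Route**

Step 1
Reactants: 1 methyl 4-bromo-3,5-dihydroxybenzoate
Product: 2 methyl 4-bromo-3,5-bis(pivaloyloxy)benzoate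
Conditions: pivaloyl chloride (2.5 equiv), Et3N (3 equiv), DMAP (5 mol%), CH2Cl2, 0 °C to rt
Reagents that add atoms: pivaloyl chloride, CC(C)(C)C(=O)Cl
Why: DMAP-catalysed O-acylation of both phenols gives esters that tolerate organozinc/palladium chemistry and are removed later by the same hydride that reduces the benzoate; no stereocentre is involved.

Step 2
Reactants: 3 (+)-sclareolide
Product: 4 sclareolide lactol (lactone C=O reduced to CH–OH, anomer mixture)
Conditions: i-Bu2AlH (1.2 equiv), CH2Cl2, −78 °C; aq KNaC4H4O6
Reagents that add atoms: none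
Why: Partial reduction of a γ-lactone to the lactol, whose aluminium hemiacetal is stable at −78 °C; C5, C8, C9 and C10 are untouched and the new anomeric centre is destroyed in step 3.

Step 3
Reactants: 4 sclareolide lactol
Product: 6 11-iododriman-8α-ol, via iodoformate 5 (not isolated)
Conditions: PhI(OAc)2 (1.1 equiv), iodine (1.0 equiv), cyclohexane/CH2Cl2, visible light, rt; aq Na2S2O3 wash, concentrate; then 7 M NH3 in MeOH, 0 °C to rt
Reagents that add atoms: iodine, [I][I]
Why: Suárez alkoxy-radical fragmentation (hypoiodite photolysis, β-scission of the C11–carbonyl carbon bond, iodine capture of the C11 radical) followed by ammonolysis of the tertiary formate; the C8–O bond and C9 are not touched, so 8α-OH and 9α-H are retained.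

Step 4
Reactants: 6 11-iododriman-8α-ol
Product: 8 11-iododrim-8(12)-ene (albicanyl iodide), via chlorosulfite 7 (not isolated)
Conditions: SOCl2 (1.5 equiv), Et3N (5 equiv), CH2Cl2, −78 °C, 20 min; chromatography on AgNO3-impregnated silica to remove minor ring B endocyclic alkenes
Reagents that add atoms: none
Why: E2 elimination of the chlorosulfite, in which the equatorial 8α-oxygen has no antiperiplanar ring C–H and only the C12 methyl hydrogens can align, so the exocyclic 8(12)-alkene is favoured; the C8 stereocentre is removed and C5, C9, C10 are untouched.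

Step 5
Reactants: 8 11-iododrim-8(12)-ene (albicanyl iodide); 2 methyl 4-bromo-3,5-bis(pivaloyloxy)benzoate
Product: 10 methyl 4-(drim-8(12)-en-11-yl)-3,5-bis(pivaloyloxy)benzoate, via alkylzinc iodide 9 (not isolated)
Conditions: Zn dust (3 equiv, activated with BrCH2CH2Br and Me3SiCl), LiCl (1.5 equiv), THF, 40 °C; then 2 (1.2 equiv), Pd(OAc)2 (4 mol%), 2-dicyclohexylphosphino-2′,6′-dimethoxybiphenyl (SPhos, 8 mol%), THF/NMP, 50 °C
Reagents that add atoms: none
Why: LiCl-promoted zinc insertion into the primary iodide and Negishi coupling with a biarylphosphine–palladium catalyst suited to di-ortho-substituted aryl bromides and primary alkylzincs; the metal sits on C11, so C9 keeps its configuration, and the esters are inert to the organozinc.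

Step 6
Reactants: 10 methyl 4-(drim-8(12)-en-11-yl)-3,5-bis(pivaloyloxy)benzoate
Product: 11 2-(drim-8(12)-en-11-yl)-5-(hydroxymethyl)benzene-1,3-diol
Conditions: LiAlH4 (4 equiv), THF, 0 °C to rt, argon; aq KNaC4H4O6, work-up kept at pH 5–6
Reagents that add atoms: none
Why: Hydride reduction turns the benzoate into the benzylic alcohol and cleaves both aryl pivalates in one operation, while the isolated 1,1-disubstituted alkene is inert; no stereocentre is affected.

Step 7
Reactants: 11 2-(drim-8(12)-en-11-yl)-5-(hydroxymethyl)benzene-1,3-diol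
Product: 13 tauranin, via hydroxy-ortho-quinone 12 (not isolated)
Conditions: [Cu(MeCN)4]PF6 (10 mol%), N,N′-di-tert-butylethylenediamine (20 mol%), Et3N (1.0 equiv), O2 (1 atm), 4 Å MS, CH2Cl2, −20 °C to rt; then 1 M aq NaHSO4
Reagents that add atoms: dioxygen, O=O
Why: Proposed new method: tyrosinase-type aerobic ortho-oxygenation applied to a 2-alkylresorcinol to give a 2-hydroxy-1,4-benzoquinone — monovalent copper with the diamine binds O2 as a side-on peroxo dicopper species, the resorcinol monophenolate coordinates, and one peroxo oxygen is delivered by electrophilic aromatic substitution to the only unsubstituted ortho carbon (also para to the second OH), the copper catecholate is oxidised to hydroxy-ortho-quinone 12, and 12 tautomerises at once to the vinylogous acid 13, held as its triethylammonium salt, which no longer accepts Michael addition from unreacted 11; because the two free ring positions of 11 are equivalent, ortho or para delivery gives the same product, the benzylic alcohol should react much more slowly without a pyridine-type co-ligand, and the alkene is not attacked; the closest known reaction types are copper/diamine-catalysed aerobic ortho-oxygenation of monophenols to ortho-quinones and the Teuber oxidation of resorcinols; no stereocentre is formed.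

**Compound list**
1 | methyl 4-bromo-3,5-dihydroxybenzoate | COC(=O)c1cc(O)c(Br)c(O)c1 | starting material
2 | methyl 4-bromo-3,5-bis(pivaloyloxy)benzoate | COC(=O)c1cc(OC(=O)C(C)(C)C)c(Br)c(OC(=O)C(C)(C)C)c1 | intermediate
3 | (+)-sclareolide, (3aR,5aS,9aS,9bR) | C[C@@]12CC[C@H]3C(C)(C)CCC[C@]3(C)[C@H]1CC(=O)O2 | starting material
4 | sclareolide lactol (anomer mixture) | C[C@@]12CC[C@H]3C(C)(C)CCC[C@]3(C)[C@H]1CC(O)O2 | intermediate
5 | 11-iododriman-8α-yl formate (iodoformate) | C[C@@]1(OC=O)CC[C@H]2C(C)(C)CCC[C@]2(C)[C@H]1CI | intermediate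
6 | 11-iododriman-8α-ol (8α-OH equatorial, 8β-CH3) | C[C@@]1(O)CC[C@H]2C(C)(C)CCC[C@]2(C)[C@H]1CI | intermediate
7 | 11-iododriman-8α-yl chlorosulfite | C[C@@]1(OS(Cl)=O)CC[C@H]2C(C)(C)CCC[C@]2(C)[C@H]1CI | intermediate
8 | 11-iododrim-8(12)-ene (albicanyl iodide) | C=C1CC[C@H]2C(C)(C)CCC[C@]2(C)[C@H]1CI | intermediate
9 | (drim-8(12)-en-11-yl)zinc iodide | C=C1CC[C@H]2C(C)(C)CCC[C@]2(C)[C@H]1C[Zn]I | intermediate
10 | methyl 4-(drim-8(12)-en-11-yl)-3,5-bis(pivaloyloxy)benzoate | C=C1CC[C@H]2C(C)(C)CCC[C@]2(C)[C@H]1Cc1c(OC(=O)C(C)(C)C)cc(C(=O)OC)cc1OC(=O)C(C)(C)C | intermediate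
11 | 2-(drim-8(12)-en-11-yl)-5-(hydroxymethyl)benzene-1,3-diol | C=C1CC[C@H]2C(C)(C)CCC[C@]2(C)[C@H]1Cc1c(O)cc(CO)cc1O | intermediate
12 | 3-(drim-8(12)-en-11-yl)-4-hydroxy-6-(hydroxymethyl)-1,2-benzoquinone (ortho-quinone tautomer of tauranin) | C=C1CC[C@H]2C(C)(C)CCC[C@]2(C)[C@H]1CC1=C(O)C=C(CO)C(=O)C1=O | intermediate
13 | tauranin, (5S,9S,10S) | C=C1CC[C@H]2C(C)(C)CCC[C@]2(C)[C@H]1CC1=C(O)C(=O)C(CO)=CC1=O | target

**Step count**
Total steps: 7. Longest linear sequence: 6 (steps 2 to 7, from 3 to 13).

**Three steps most likely to fail**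

Step 7 (the new step). Risks are catalyst arrest through chelation of copper by the hydroxyquinonate, over-oxidation of the benzylic alcohol, and oxidative dimerisation of 11. The fallback sets out from 11 and comes back at 13. It replaces catalytic oxygen-atom transfer from O2 by the known stoichiometric Teuber oxidation: (KO3S)2NO (potassium nitrosodisulfonate, 2.5 equiv), aq KH2PO4, acetone/water, 0 °C. The nitroxyl radical couples at the ring carbon para to one hydroxyl and the adduct collapses to the hydroxy-para-quinone; symmetry again allows only 13. This fallback makes no new compound (F0).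

Step 5. Risks are slow transmetalation of the β-branched alkylzinc onto the di-ortho-acyloxy arylpalladium and β-hydride elimination. The fallback sets out from 8 and comes back at 11. It reverses the polarity and makes the bond by iron-catalysed radical coupling of the alkyl iodide with an aryl Grignard reagent. Commercial 3,5-dihydroxybenzyl alcohol is protected (MOMCl, i-Pr2NEt, CH2Cl2) to 1,3-bis(methoxymethoxy)-5-[(methoxymethoxy)methyl]benzene F1. n-BuLi/TMEDA (THF, 0 °C) lithiates between the two aryl OMOM groups to give the aryllithium F2, and MgBr2·OEt2 converts it into the arylmagnesium bromide F3. Slow addition of F3 to 8 with Fe(acac)3 (5 mol%)/TMEDA in THF at 0 °C gives 2-(drim-8(12)-en-11-yl)-1,3-bis(methoxymethoxy)-5-[(methoxymethoxy)methyl]benzene F4. ZnBr2/n-PrSH (CH2Cl2, 0 °C) removes all three MOM groups without acid strong enough to move the alkene and gives 11, so step 6 is skipped.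

Step 4. Risks are formation of ring B endocyclic alkenes or the tertiary chloride, and loss of the light-sensitive iodide. The fallback sets out from 5 (isolated after the fragmentation instead of being ammonolysed) and comes back at 10. It moves alkene formation behind the coupling and runs it as a thermal syn-elimination on an iodide-free substrate. Zn/LiCl (THF, 25 °C) converts 5 into [8α-(formyloxy)driman-11-yl]zinc iodide F5. Negishi coupling with 2 (Pd(OAc)2, SPhos) gives methyl 4-[8α-(formyloxy)driman-11-yl]-3,5-bis(pivaloyloxy)benzoate F6. NH3/MeOH at 0 °C removes only the formate to give methyl 4-(8α-hydroxydriman-11-yl)-3,5-bis(pivaloyloxy)benzoate F7. The Burgess reagent (methyl N-(triethylammoniosulfonyl)carbamate, benzene, 50 °C) dehydrates F7 to 10.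

**Further compounds**
F0 | step 7 | none | none
F1 | step 5 | 1,3-bis(methoxymethoxy)-5-[(methoxymethoxy)methyl]benzene | COCOCc1cc(OCOC)cc(OCOC)c1
F2 | step 5 | {2,6-bis(methoxymethoxy)-4-[(methoxymethoxy)methyl]phenyl}lithium | [Li]c1c(OCOC)cc(COCOC)cc1OCOC
F3 | step 5 | {2,6-bis(methoxymethoxy)-4-[(methoxymethoxy)methyl]phenyl}magnesium bromide | Br[Mg]c1c(OCOC)cc(COCOC)cc1OCOC
F4 | step 5 | 2-(drim-8(12)-en-11-yl)-1,3-bis(methoxymethoxy)-5-[(methoxymethoxy)methyl]benzene | C=C1CC[C@H]2C(C)(C)CCC[C@]2(C)[C@H]1Cc1c(OCOC)cc(COCOC)cc1OCOC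
F5 | step 4 | [8α-(formyloxy)driman-11-yl]zinc iodide | C[C@@]1(OC=O)CC[C@H]2C(C)(C)CCC[C@]2(C)[C@H]1C[Zn]I
F6 | step 4 | methyl 4-[8α-(formyloxy)driman-11-yl]-3,5-bis(pivaloyloxy)benzoate | C[C@@]1(OC=O)CC[C@H]2C(C)(C)CCC[C@]2(C)[C@H]1Cc1c(OC(=O)C(C)(C)C)cc(C(=O)OC)cc1OC(=O)C(C)(C)C
F7 | step 4 | methyl 4-(8α-hydroxydriman-11-yl)-3,5-bis(pivaloyloxy)benzoate | C[C@@]1(O)CC[C@H]2C(C)(C)CCC[C@]2(C)[C@H]1Cc1c(OC(=O)C(C)(C)C)cc(C(=O)OC)cc1OC(=O)C(C)(C)C
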